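## Retrosynthetic overview
1. The target is a pseudo-C2 dimer of two identical, homochiral 6/7 oxepane-fused β-cyclogeranyl-type units. The CH2CH2 bridge is disconnected by an alkyl–alkenyl Suzuki coupling between a B-alkyl-9-BBN (right half, C9-OTBS) and an enol triflate (left half, C9 ketone).
2. Both halves come from one building block, the trans-fused oxepane enol triflate **14**. The oxepane is closed by the proposed new step, a Co-H HAT Markovnikov 7-exo hydroalkoxylation of an isopropenyl carbinol silyl ether by the C4–OH.
3. The carbocycle, the quaternary methyl centre and the C4–O centre come from (S)-Wieland–Miescher ketone. NaBH4 reduction sets C4–O cis to the angular methyl, and oxidative opening of the enone ring unmasks the C9 carboxyl. Methylation and enol triflation give the tetrasubstituted triflate, and the C9 stereocentre is set by CBS reduction.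
4. Ring order: carbocycle (from the Wieland–Miescher ketone), then oxepane (HAT), then the two halves are linked.

Assumptions: (S)-Me-CBS gives the (R)-C9 allylic alcohol (isopropenyl treated as the large group). The two halves of the target have the same configuration (checked from the SMILES), so one building block serves both; the left-half C9 stereocentre is destroyed by oxidation to the ketone.

## Route

**Step 1**
Reactants: **1** (S)-Wieland–Miescher ketone
Product: **2** (4aS,5S)-5-hydroxy-4a-methyl-4,4a,5,6,7,8-hexahydronaphthalen-2(3H)-one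
Conditions: NaBH4, EtOH, −20 °C
Reagents that add atoms: none
Why: Chemoselective NaBH4 reduction of the saturated ketone by axial attack anti to the angular methyl gives the equatorial OH cis to the methyl, which is the C4 configuration of the target.

**Step 2**
Reactants: **2**
Product: **3** C4-triethylsilyl ether of **2**
Conditions: TESCl, imidazole, DMF, rt
Reagents that add atoms: TESCl, CC[Si](Cl)(CC)CC
Why: Silylation protects the neopentylic alcohol with a group that can later be removed selectively in the presence of TBS.

**Step 3**
Reactants: **3**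
Product: **4** 3-[(1R,6S)-1-methyl-2-oxo-6-(triethylsilyloxy)cyclohexyl]propanoic acid
Conditions: O3, CH2Cl2/MeOH, −78 °C; then 30% H2O2, NaHCO3, 0 °C → rt
Reagents that add atoms: ozone, O=[O+][O-]; hydrogen peroxide, OO
Why: Oxidative ozonolysis of the enone (as in testosterone seco-acid formation) cleaves C=C, loses the α-carbon as formate/CO2, and leaves a ring ketone plus the C9 carboxylic acid; no stereocentre is touched.

**Step 4**
Reactants: **4**
Product: **5** 3-[(1R,6S)-1,3-dimethyl-2-oxo-6-(triethylsilyloxy)cyclohexyl]propanoic acid (C3 epimers, about 1:1)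
Conditions: LDA (2.2 equiv), THF, −78 → 0 °C; then MeI (1.2 equiv), −78 °C → rt
Reagents that add atoms: MeI, CI
Why: Acid deprotonation followed by regiospecific enolate formation at the only enolisable ketone α-carbon, then SN2 methylation (dianion alkylation) installs the future C1 methyl; the new epimeric centre is destroyed in Step 6.

**Step 5**
Reactants: **5**
Product: **6** methyl ester of **5**
Conditions: TMSCHN2, PhMe/MeOH, 0 °C
Reagents that add atoms: TMSCHN2, C[Si](C)(C)[C-]=[N+]=N
Why: Mild esterification that leaves the ketone and the silyl ether untouched.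

**Step 6**
Reactants: **6**
Product: **7** methyl 3-[(1R,6S)-1,3-dimethyl-2-(triflyloxy)-6-(triethylsilyloxy)cyclohex-2-en-1-yl]propanoate
Conditions: KHMDS, THF, −78 °C; then PhNTf2, −78 → 0 °C
Reagents that add atoms: PhNTf2, O=S(=O)(N(c1ccccc1)S(=O)(=O)C(F)(F)F)C(F)(F)F
Why: Kinetic enolisation can only occur toward C3 because the other α-carbon is quaternary, giving the tetrasubstituted β-cyclogeranyl-type enol triflate exclusively (enol triflation).

**Step 7**
Reactants: **7**
Product: **8** aldehyde, 3-[(1R,6S)-...]propanal
Conditions: DIBAL-H (1.05 equiv), CH2Cl2, −78 °C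
Reagents that add atoms: none
Why: Partial ester reduction at −78 °C (DIBAL) leaves the enol triflate and TES ether intact, and the ring ketone is already masked as the triflate.

**Step 8**
Reactants: **8**
Product: **9** allylic alcohol with a 3-hydroxy-4-methylpent-4-en-1-yl side chain (C9 epimers about 1:1)
Conditions: isopropenylMgBr, THF, −78 °C
Reagents that add atoms: isopropenylmagnesium bromide, CC(=C)[Mg]Br
Why: Grignard 1,2-addition to the aldehyde at −78 °C is faster than attack on the triflate; the C9 epimer mixture is funnelled through Step 9.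

**Step 9**
Reactants: **9**
Product: **10** isopropenyl ketone (enone)
Conditions: DMP, NaHCO3, CH2Cl2, rt
Reagents that add atoms: none
Why: Dess–Martin oxidation erases the C9 epimer mixture and provides a prochiral enone.

**Step 10**
Reactants: **10**
Product: **11** (1R,6S)-1-[(3R)-3-hydroxy-4-methylpent-4-en-1-yl]-1,3-dimethyl-6-(triethylsilyloxy)cyclohex-2-en-2-yl triflate
Conditions: (S)-Me-CBS (20 mol%), catecholborane, PhMe, −78 °C
Reagents that add atoms: none
Why: Corey–Bakshi–Shibata reduction under catalyst control sets the C9 (R) configuration that the right half of the target requires.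

**Step 11**
Reactants: **11**
Product: **12** C9-tert-butyldimethylsilyl ether of **11**
Conditions: TBSCl, imidazole, DMAP, DMF, rt
Reagents that add atoms: TBSCl, C[Si](C)(C(C)(C)C)Cl
Why: The C9 oxygen must be silylated so that the cation-like intermediate in Step 13 cannot undergo semipinacol hydride shift; TBS is orthogonal to TES.

**Step 12**
Reactants: **12**
Product: **13** C4-free alcohol (C9-OTBS, isopropenyl, enol triflate)
Conditions: PPTS, MeOH/CH2Cl2, 25–35 °C
Reagents that add atoms: none
Why: Mild acid methanolysis cleaves the less hindered TES ether selectively in the presence of the secondary TBS ether and the enol triflate.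

**Step 13**
Reactants: **13**
Product: **14** trans-fused 6/7 oxepane enol triflate: angular methyl and C4–O cis, C9 (R)-OTBS, gem-dimethyl ether carbon C10
Conditions: Co(II)-salen catalyst (5 mol%), N-fluoro-2,4,6-trimethylpyridinium BF4 (2 equiv), PhSiH3 (1.5 equiv), PhCF3, 25 °C
Reagents that add atoms: none (net addition of H only)
Why: Proposed new method: Co(salen) HAT/radical-polar-crossover Markovnikov hydroalkoxylation, extended to a 7-exo closure. Co(III)–H transfers H• to the terminal CH2 of the 1,1-disubstituted alkene to give the tertiary C10 radical, which is captured by Co(II) and oxidised to a cationic alkyl-Co(IV) that the neighbouring C4–OH displaces in a 7-exo closure. Only the 7-membered ring is geometrically possible, the C4 and C9 centres are untouched, and the C10 gem-dimethyl carbon is formed from CH2 plus H. The closest known reaction is Co-salen alkene hydroalkoxylation to 5- and 6-membered ethers, which has not been shown for oxepane formation or for tertiary centres flanked by a silyloxy-bearing carbon.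

**Step 14**
Reactants: **14**
Product: **15** C9-hydroxy oxepane enol triflate (C9 R)
Conditions: HF·pyridine, pyridine, THF, 25–45 °C
Reagents that add atoms: none
Why: Buffered fluoride removes the hindered TBS ether without cleaving the enol triflate.

**Step 15**
Reactants: **15**
Product: **16** C9-ketone oxepane enol triflate (left half)
Conditions: DMP, NaHCO3, CH2Cl2, rt
Reagents that add atoms: none
Why: Dess–Martin oxidation gives the α-alkoxy ketone; the C9 centre is destroyed, so its configuration is irrelevant.

**Step 16**
Reactants: **14** and tributyl(vinyl)stannane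
Product: **17** C2-vinyl diene (C9-OTBS oxepane)
Conditions: Pd(PPh3)4 (10 mol%), LiCl, CuCl, DMF, 70 °C
Reagents that add atoms: tributyl(vinyl)stannane, C=C[Sn](CCCC)(CCCC)CCCC
Why: Stille coupling of the hindered cyclogeranyl-type triflate with a vinylstannane, a precedented transformation for carotenoid-type triflates, installs the first bridge carbons.

**Step 17**
Reactants: **17**
Product: **18** B-[2-(cyclohexenyl)ethyl]-9-BBN (used in situ)
Conditions: 9-BBN dimer (0.55 equiv), THF, 0 °C → rt
Reagents that add atoms: 9-BBN, C1CC2CCCC(C1)B2
Why: Anti-Markovnikov hydroboration occurs only at the unhindered terminal vinyl group and leaves the tetrasubstituted alkene and the OTBS untouched.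

**Step 18**
Reactants: **18** and **16**
Product: **19** TBS-protected target
Conditions: PdCl2(dppf) (10 mol%), AsPh3, Cs2CO3, THF/DMF/H2O, 50 °C
Reagents that add atoms: none
Why: B-alkyl Suzuki–Miyaura coupling joins the primary alkylborane to the tetrasubstituted enol triflate and forms the CH2CH2 linker; the ketone, TBS ether and oxepane survive.

**Step 19**
Reactants: **19**
Product: **20** target
Conditions: HF·pyridine, pyridine, THF, 25–40 °C
Reagents that add atoms: none
Why: Desilylation reveals the right-half C9 (R) secondary alcohol; no stereocentre is affected.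

## Compound list
1 | (S)-Wieland–Miescher ketone | C[C@]12CCC(=O)C=C1CCCC2=O | starting material
2 | (4aS,5S)-ketol | O[C@H]1CCCC2=CC(=O)CC[C@]12C | intermediate
3 | C4-OTES enone | CC[Si](CC)(CC)O[C@H]1CCCC2=CC(=O)CC[C@]12C | intermediate
4 | keto acid | CC[Si](CC)(CC)O[C@H]1CCCC(=O)[C@]1(C)CCC(=O)O | intermediate
5 | α-methyl keto acid (C3 epimers) | CC[Si](CC)(CC)O[C@H]1CCC(C)C(=O)[C@]1(C)CCC(=O)O | intermediate
6 | methyl ester | CC[Si](CC)(CC)O[C@H]1CCC(C)C(=O)[C@]1(C)CCC(=O)OC | intermediate
7 | enol triflate ester | CC[Si](CC)(CC)O[C@H]1CCC(C)=C(OS(=O)(=O)C(F)(F)F)[C@]1(C)CCC(=O)OC | intermediate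
8 | aldehyde | CC[Si](CC)(CC)O[C@H]1CCC(C)=C(OS(=O)(=O)C(F)(F)F)[C@]1(C)CCC=O | intermediate
9 | allylic alcohol (C9 mixture) | CC[Si](CC)(CC)O[C@H]1CCC(C)=C(OS(=O)(=O)C(F)(F)F)[C@]1(C)CCC(O)C(C)=C | intermediate
10 | enone | CC[Si](CC)(CC)O[C@H]1CCC(C)=C(OS(=O)(=O)C(F)(F)F)[C@]1(C)CCC(=O)C(C)=C | intermediate
11 | (R)-allylic alcohol | CC[Si](CC)(CC)O[C@H]1CCC(C)=C(OS(=O)(=O)C(F)(F)F)[C@]1(C)CC[C@@H](O)C(C)=C | intermediate
12 | C9-OTBS | CC[Si](CC)(CC)O[C@H]1CCC(C)=C(OS(=O)(=O)C(F)(F)F)[C@]1(C)CC[C@@H](O[Si](C)(C)C(C)(C)C)C(C)=C | intermediate
13 | C4-OH, C9-OTBS | O[C@H]1CCC(C)=C(OS(=O)(=O)C(F)(F)F)[C@]1(C)CC[C@@H](O[Si](C)(C)C(C)(C)C)C(C)=C | intermediate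
14 | oxepane enol triflate, C9-OTBS | CC1=C(OS(=O)(=O)C(F)(F)F)[C@]2(C)CC[C@@H](O[Si](C)(C)C(C)(C)C)C(C)(C)O[C@H]2CC1 | intermediate
15 | C9-OH oxepane enol triflate | CC1=C(OS(=O)(=O)C(F)(F)F)[C@]2(C)CC[C@@H](O)C(C)(C)O[C@H]2CC1 | intermediate
16 | C9-ketone oxepane enol triflate | CC1=C(OS(=O)(=O)C(F)(F)F)[C@]2(C)CCC(=O)C(C)(C)O[C@H]2CC1 | intermediate
17 | vinyl diene | CC1=C(C=C)[C@]2(C)CC[C@@H](O[Si](C)(C)C(C)(C)C)C(C)(C)O[C@H]2CC1 | intermediate
18 | B-alkyl-9-BBN | CC1=C(CCB2C3CCCC2CCC3)[C@]2(C)CC[C@@H](O[Si](C)(C)C(C)(C)C)C(C)(C)O[C@H]2CC1 | intermediate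
19 | TBS-protected target | CC1=C(CCC2=C(C)CC[C@@H]3OC(C)(C)[C@H](O[Si](C)(C)C(C)(C)C)CC[C@@]23C)[C@]2(C)CCC(=O)C(C)(C)O[C@H]2CC1 | intermediate
20 | target | CC1=C(CCC2=C(C)CC[C@@H]3OC(C)(C)[C@H](O)CC[C@@]23C)[C@]2(C)CCC(=O)C(C)(C)O[C@H]2CC1 | target

## Totals
Total steps: 19. Longest linear sequence: 17 steps, from **1** through Steps 1–13, 16, 17, 18 and 19.

## Three steps most likely to fail
1. **Step 13 (proposed new 7-exo HAT hydroalkoxylation).** Possible problems are alkene reduction or isomerisation, or a semipinacol or 1,2-silyl shift of the β-silyloxy tertiary cation. Fallback: intramolecular alkoxymercuration of **13** (Hg(OTf)2, then NaBH4 demercuration), which forms the same Markovnikov 7-exo tertiary ether by a different mechanism using known chemistry.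
2. **Step 18 (hindered sp3–sp2 Suzuki coupling between two neopentylic tetrasubstituted units).** Fallback: change the bond construction. Couple **16** with TMS-acetylene (Sonogashira), remove the TMS group, couple with **14** (Sonogashira), then hydrogenate the alkyne over Pd/C to CH2CH2, leaving the hindered tetrasubstituted alkenes.
3. **Step 10 (CBS reduction: enantiomer assignment and remote-stereocentre selectivity).** Fallback: use the C9 epimer mixture from Step 8, protect as TBS, separate the epimers and assign them (Mosher analysis), and invert the undesired epimer by Mitsunobu p-nitrobenzoate inversion followed by hydrolysis.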